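## Structural features

The target is a ten-membered carbocycle, numbered here C6(OH)–C7(iPr)–C8(O-acyl)–C9H2–C10(Me)=C1H–C2H2–C3H2–C4(Me)=C5H–(back to C6). Its only other ring is the benzene ring of a 4-hydroxy-3-methoxybenzoate (vanillate) attached through O8. Both trisubstituted ring alkenes are Z, and the three contiguous stereocentres C6 (R), C7 (S) and C8 (R) carry an allylic hydroxyl, an isopropyl group and the ester oxygen in a 6,7-trans, 7,8-cis relationship. Fragile points are the secondary allylic alcohol at C6, the ester (1,3-acyl shift from O8 to O6 under base), the free phenol, and the skipped diene in a strained medium ring (acid-induced transannular reactions). The real difficulty is to close the ten-membered ring while fixing two Z trisubstituted alkenes and keeping the two secondary oxygens distinguishable, O6 free and O8 acylated. The feature exploited is that O8, C8, C7, C6, C5 and C4 are the six ring atoms of a 3,4-dihydro-2H-pyran: its half-chair holds the three substituents equatorial, and its enol ether oxygen is necessarily cis to C6 across C4=C5, the position C3 must take. Exchanging that oxygen for C3 with retention therefore gives the Z C4=C5 alkene, the carbocycle and a free O8 in one event, while the Z C1=C10 alkene is traced to a benzene ring.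

## Logic of the disconnections

24 is first cut at its two O–Si bonds (O6 and the phenol oxygen) to give 23. One fluoride treatment then ends the synthesis, and the allylic alcohol and the phenol stay masked until then. The demand is a desilylation mild enough not to move the acyl group from O8 to O6.

23 is cut at the acyl C–O8 bond into 19 and 22. This separates the aromatic part completely and leaves 19 with exactly one free hydroxyl. The demand is acylation of a hindered secondary alcohol next to the isopropyl-bearing carbon.

19 is cut at the ring bond C3–C4, and O8 is reconnected to C4, giving 17 (through 18). One bond and one ring are removed. The ten-membered ring becomes a six-membered heterocycle with a side chain, the Z geometry of C4=C5 becomes a consequence of ring membership, and O8 is distinguished from O6 by construction. The demand is a stereoretentive exchange of a vinylic C–O bond for a C–C bond in a ring-closing mode.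

17 is simplified by functional-group changes that cut no skeletal bond: C3–Br to C3–OH (16), C3 alcohol to the ester (15), O6–Si to O6–H (14), the C6–H bond to the ketone (13), and the C7 configuration to the epimeric mixture (12). Each change lowers the stereochemical or protecting-group load. The demands are axial hydride delivery at C6, a thermodynamic preference for the trans C7/C8 arrangement, and non-acidic handling of the allylic enol ether.

12 is cut at C7–C8 and at O8–C4 into 4 and 10 (through 11). The heterocycle is exchanged for an aldehyde and a 1-alkoxy-3-siloxy diene, and C8 becomes the single centre to be controlled by a catalyst. The demand is face-selective addition to an aldehyde that is β,γ-unsaturated and easily isomerised.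

4 is cut back to 2 and then 1 by reconnecting C8 and C3 as a ring double bond (through 3). The Z geometry of C1=C10 is thereby inherited from a six-membered ring, and the two chain ends arise differentiated as aldehyde and ester. The demand is cleavage of the enol ether double bond only.

10 is cut at O–Si to 8 (through 9), 8 at its O–C4 bond to 7, and 7 at the C5–C6 bond into 5 and 6. An ynone that can be enolised on one side only is used, because a 2,4-dione with two different flanks cannot be steered reliably to the required enol ether. The demand is kinetic α′-deprotonation of a vinylogous ester.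

22 is cut at its aryl O–Si bond to 20 (through 21). The demand is selective hydrolysis of a silyl ester beside an aryl silyl ether.

## Other disconnections considered

Alternative 1: Retrosynthetically C6 is joined to C9, leading to the bicyclic siloxycyclobutanone A2, whose four-membered ring (C6–C7–C8–C9) is fused to a dimethylcyclooctadiene. A2 would come from the isoprene dimer A3 by allylic oxidation, enol silylation and a ketene [2+2] cycloaddition. In the forward key step fluoride frees the C6 alkoxide and retro-aldol cleavage of C6–C9 merges both rings into the dione A1.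
- In its favour: both Z alkenes are locked by the eight-membered template from the outset. The fragmentation is strain-driven, unimolecular, needs no dilution and belongs to a known reaction type. The ring is reached in very few steps.
- Against it here: A1 carries none of the three stereocentres, and its C7 is an epimerising, largely enolised dicarbonyl carbon. Both carbonyl groups would have to be reduced with regio-, diastereo- and enantiocontrol in a flexible medium ring, and the two hydroxyls then told apart. The C8 ketone may also move into conjugation with C1=C10.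
- Comparison: on the security of the ring-forming event and on step count up to the ring, this alternative is better than the chosen plan. On structure the chosen plan is stronger, since C6, C7 and C8 are set on a six-membered chair before the large ring exists and O8 emerges free with O6 masked. The early step advantage of the alternative is likely to be spent on late stereochemical and protecting-group work.

Alternative 2: The cut is the C6–C7 bond, leading to the open-chain Z,Z bromo aldehyde A5. In the forward key step CrCl2 turns the allylic bromide into an allylchromium species that adds through its γ-carbon C7 to the C6 aldehyde, closing the ring to A4 and creating the C6 hydroxyl and a C7 isopropenyl group together.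
- In its favour: intramolecular chromium-mediated allylation is an established route to medium-ring homoallylic alcohols and follows the presumed biogenesis. Its cyclic transition state usually gives the anti C6/C7 relationship needed.
- Against it here: A5 requires two Z trisubstituted alkenes built one after the other in a linear sequence, and its Z enal isomerises easily. Induction from C8 onto C7 is uncertain. After ring closure the isopropenyl group must be hydrogenated beside two ring alkenes, and the oxygens must be re-ordered (mask O6, free O8, acylate, unmask).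
- Comparison: in precedent for the ring closure this alternative is better than the chosen plan. It also forms two stereocentres in the ring-closing step, which is an equal or better point provided the selectivity holds, whereas the chosen plan forms none there and relies on the preformed chair. On step economy the chosen plan should be shorter, because both alkene geometries come from rings and the hydroxyls emerge differentiated.

Alternative 3: Retrosynthetically C6 is joined to C10, giving the cis-fused hydroazulene A7 with a tertiary C6 hydroxyl and a C1 mesylate. In the forward key step KN(SiMe3)2 forms the C6 alkoxide and a Grob fragmentation breaks C6–C10 while C6=O and C1=C10 form, giving the dienone A6.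
- In its favour: the fragmentation is concerted and stereospecific, so the anti-periplanar C6–C10 and C1–O bonds fix the Z geometry of C1=C10. C4=C5 is Z because it lies in the seven-membered ring, C7 and C8 are set on a rigid bicycle, and no dilution is needed.
- Against it here: A7 has five stereocentres, including a quaternary carbon next to a tertiary alcohol, and three of them are built only to be destroyed. A6 still lacks the C6 centre, and reduction of a conjugated ketone in a flexible ring beside an epimerisable C7 is uncertain. The oxygens also emerge the wrong way round for acylation (O8 silylated, O6 free).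
- Comparison: as a ring-forming event this alternative is better founded than the chosen step. On structure the chosen plan needs far less stereochemical scaffolding. On step economy the chosen plan should be markedly shorter.

Key step: step 12

Assumption: the (S)-BINOL–titanium catalyst is taken to direct the diene to the Si face of aldehyde 4, as expected for unbranched aliphatic aldehydes; if the sense is opposite, (R)-BINOL is used and nothing else changes.

Remark on descriptors: the spatial arrangement at C6, C7 and C8 is the same from 13 to 24. The letters change only with substituent priorities: ring position 3 is R in 13, S in 14 and R in 15–18; C7 is R in 19 and 23 and S in 24; C6 is S as pyran position 4 and R in the carbocycle.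

Step 1
Reactants: 1 4-methylanisole
Product: 2 1-methoxy-4-methylcyclohexa-1,4-diene
Conditions: Li, NH3 (l), THF, t-BuOH, −78 → −33 °C
Reagents that add atoms: none
Why: Birch reduction; the two donor substituents end up on the two remaining double bonds, which gives the 1,4-diene with the enol ether needed for the next step.

Step 2
Reactants: 2 1-methoxy-4-methylcyclohexa-1,4-diene
Product: 4 methyl (3Z)-4-methyl-6-oxohex-3-enoate, via methoxy hydroperoxide 3 (not isolated)
Conditions: O3 (1.0 equiv), CH2Cl2/MeOH, −78 °C; then Me2S, −78 °C → rt
Reagents that add atoms: ozone O=[O+][O-]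
Why: Chemoselective ozonolysis: the electron-rich enol ether double bond should react far faster than the trisubstituted alkene, giving ester and aldehyde ends already differentiated; the Z geometry is inherited from the ring, and the β,γ-unsaturated aldehyde is used at once without chromatography.

Step 3
Reactants: 5 3-methylbutanoyl chloride; 6 propyne
Product: 7 6-methylhept-2-yn-4-one
Conditions: PdCl2(PPh3)2 (2 mol %), CuI (4 mol %), Et3N, THF, 0 °C → rt
Reagents that add atoms: none
Why: Acyl Sonogashira coupling of an acid chloride with a terminal alkyne; the ynone can be enolised only on the isobutyl side, which settles the regiochemistry of the later diene.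

Step 4
Reactants: 7 6-methylhept-2-yn-4-one
Product: 8 (2E)-2-methoxy-6-methylhept-2-en-4-one
Conditions: MeOH (5 equiv), PBu3 (10 mol %), CH2Cl2, rt
Reagents that add atoms: methanol CO
Why: Phosphine-catalysed conjugate addition of an alcohol to an ynone (oxa-Michael addition) places the methoxy group on the alkyne carbon remote from the carbonyl; the E isomer is expected to prevail and the geometry is of no consequence later.

Step 5
Reactants: 8 (2E)-2-methoxy-6-methylhept-2-en-4-one
Product: 10 (2E,4Z)-2-methoxy-6-methyl-4-(trimethylsilyloxy)hepta-2,4-diene, via lithium dienolate 9 (not isolated)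
Conditions: LiN(iPr)2, THF, −78 °C; then Me3SiCl, Et3N, −78 °C → rt
Reagents that add atoms: chlorotrimethylsilane C[Si](C)(C)Cl
Why: Kinetic deprotonation of a vinylogous ester takes place at the α′ methylene and O-silylation gives the 1-alkoxy-3-siloxy diene; the geometry of the new enol ether (drawn 4Z) does not matter because C7 is equilibrated in step 7.

Step 6
Reactants: 4 methyl (3Z)-4-methyl-6-oxohex-3-enoate; 10 (2E,4Z)-2-methoxy-6-methyl-4-(trimethylsilyloxy)hepta-2,4-diene
Product: 12 methyl (3Z)-4-methyl-5-[(2R)-6-methyl-4-oxo-3-(propan-2-yl)-3,4-dihydro-2H-pyran-2-yl]pent-3-enoate (both C3 epimers), via silyl aldol adduct 11 (not isolated)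
Conditions: Ti(OiPr)4 (10 mol %), (S)-BINOL (20 mol %), 4 Å MS, Et2O, −20 °C; then CF3CO2H, CH2Cl2, 0 °C
Reagents that add atoms: none
Why: Catalytic asymmetric hetero-Diels–Alder reaction in its stepwise Mukaiyama aldol–cyclisation form: the isopropyl-bearing diene terminus adds to the Si face of the titanium-bound aldehyde and sets C8 as R, then acid closes the ring by oxa-Michael addition with loss of methoxytrimethylsilane; C7 is not controlled here and is corrected in step 7.

Step 7
Reactants: 12 methyl (3Z)-4-methyl-5-[(2R)-6-methyl-4-oxo-3-(propan-2-yl)-3,4-dihydro-2H-pyran-2-yl]pent-3-enoate (both C3 epimers)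
Product: 13 methyl (3Z)-4-methyl-5-[(2R,3R)-6-methyl-4-oxo-3-(propan-2-yl)-3,4-dihydro-2H-pyran-2-yl]pent-3-enoate
Conditions: DBU (0.1 equiv), PhMe, 0 °C → rt; cis isomer recycled
Reagents that add atoms: none
Why: Base-catalysed epimerisation through the enolate α to the ketone sets C7 under thermodynamic control, the trans isomer with both substituents equatorial being expected to be favoured; a catalytic amine in an aprotic solvent is chosen to spare the skipped ester, and the endocyclic C8–O bond is poorly aligned for β-elimination, so C8 should hold.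

Step 8
Reactants: 13 methyl (3Z)-4-methyl-5-[(2R,3R)-6-methyl-4-oxo-3-(propan-2-yl)-3,4-dihydro-2H-pyran-2-yl]pent-3-enoate
Product: 14 methyl (3Z)-5-[(2R,3S,4S)-4-hydroxy-6-methyl-3-(propan-2-yl)-3,4-dihydro-2H-pyran-2-yl]-4-methylpent-3-enoate
Conditions: NaBH4, CeCl3·7H2O, MeOH, −78 → −40 °C
Reagents that add atoms: none
Why: Luche reduction gives 1,2-reduction of the vinylogous ester carbonyl and leaves the methyl ester alone; hydride should enter axially on the half-chair with equatorial substituents, placing the new C6 hydroxyl equatorial and trans to the isopropyl group.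

Step 9
Reactants: 14 methyl (3Z)-5-[(2R,3S,4S)-4-hydroxy-6-methyl-3-(propan-2-yl)-3,4-dihydro-2H-pyran-2-yl]-4-methylpent-3-enoate
Product: 15 methyl (3Z)-4-methyl-5-[(2R,3R,4S)-6-methyl-3-(propan-2-yl)-4-{[tri(propan-2-yl)silyl]oxy}-3,4-dihydro-2H-pyran-2-yl]pent-3-enoate
Conditions: i-Pr3SiOTf, 2,6-lutidine, CH2Cl2, −78 → 0 °C
Reagents that add atoms: triisopropylsilyl triflate CC(C)[Si](OS(=O)(=O)C(F)(F)F)(C(C)C)C(C)C
Why: Silylation of a hindered secondary alcohol with a silyl triflate under basic conditions, which protects the acid-labile allylic enol ether from ionisation; the bulky group later shields the allylic C6–O bond.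

Step 10
Reactants: 15 methyl (3Z)-4-methyl-5-[(2R,3R,4S)-6-methyl-3-(propan-2-yl)-4-{[tri(propan-2-yl)silyl]oxy}-3,4-dihydro-2H-pyran-2-yl]pent-3-enoate
Product: 16 (3Z)-4-methyl-5-[(2R,3R,4S)-6-methyl-3-(propan-2-yl)-4-{[tri(propan-2-yl)silyl]oxy}-3,4-dihydro-2H-pyran-2-yl]pent-3-en-1-ol
Conditions: LiAlH4, Et2O, 0 °C; aq. NaOH work-up
Reagents that add atoms: none
Why: Hydride reduction of the ester to the primary alcohol; the reagent is not Lewis acidic, so the enol ether and the silyl ether should be untouched, and the work-up is kept basic.

Step 11
Reactants: 16 (3Z)-4-methyl-5-[(2R,3R,4S)-6-methyl-3-(propan-2-yl)-4-{[tri(propan-2-yl)silyl]oxy}-3,4-dihydro-2H-pyran-2-yl]pent-3-en-1-ol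
Product: 17 (2R,3R,4S)-2-[(2Z)-5-bromo-2-methylpent-2-en-1-yl]-6-methyl-3-(propan-2-yl)-4-{[tri(propan-2-yl)silyl]oxy}-3,4-dihydro-2H-pyran
Conditions: CBr4, PPh3, 2,6-lutidine, CH2Cl2, 0 °C
Reagents that add atoms: carbon tetrabromide BrC(Br)(Br)Br
Why: Appel reaction, an SN2 displacement at the primary carbon; the amine buffer keeps traces of HBr away from the enol ether.

Step 12
Reactants: 17 (2R,3R,4S)-2-[(2Z)-5-bromo-2-methylpent-2-en-1-yl]-6-methyl-3-(propan-2-yl)-4-{[tri(propan-2-yl)silyl]oxy}-3,4-dihydro-2H-pyran
Product: 19 (1R,3Z,7Z,9R,10R)-3,7-dimethyl-10-(propan-2-yl)-9-{[tri(propan-2-yl)silyl]oxy}cyclodeca-3,7-dien-1-ol, via Grignard reagent 18 (not isolated)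
Conditions: Mg turnings (I2-activated), THF, 30 °C; then addition over 10 h to Ni(cod)2 (10 mol %), dcype [1,2-bis(dicyclohexylphosphino)ethane] (12 mol %), PhMe, 80 °C, 2 mM; H2O quench
Reagents that add atoms: none
Why: Proposed new method: the primary Grignard reagent 18 forms at C3 without touching the enol ether, and on slow addition zerovalent nickel, helped by magnesium bound to the ring oxygen, should insert into the vinylic C4–O bond, accept the tethered C3 alkyl group by transmetalation and form C3–C4 by reductive elimination. The closest known reaction type is the intermolecular nickel-catalysed Kumada-type coupling of methyl, aryl or silylmethyl Grignard reagents with dihydrofurans and dihydropyrans, which opens the ring to Z alkenols with retention; neither a ring-closing mode nor an alkyl partner with allylic β-hydrogens is covered by it. The ten-membered ring closes by sp3–sp2 reductive elimination from an eleven-membered alkyl(alkenyl)nickel metallacycle, and the same event opens the six-membered heterocycle. No stereocentre is formed; C6, C7 and C8 were set on the pyran chair and lie outside the bonds that change. The selectivity needed is geometric: retention at C4 puts C3 where the oxygen stood, cis to C6, which gives Z C4=C5, and this is secured by the ring-fixed enol ether geometry and the stereoretentive course of oxidative addition and reductive elimination at an alkenyl carbon. Ring closure must also beat intermolecular coupling, which the Z C1=C10 turn in the tether and the low stationary concentration are meant to ensure. β-Hydride elimination from C2, which would give a diene and a reduced C4–H product, is the main competitor, and the chelating electron-rich diphosphine is chosen in place of NiCl2(PPh3)2 of the parent reaction because it leaves no free cis site and speeds reductive elimination. The allylic C6–O bond should stay intact because the bulky silyl ether is a poor and shielded leaving group, whereas the expelled alkoxide is O8, which therefore emerges as the only free hydroxyl.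

Step 13
Reactants: 20 vanillic acid (4-hydroxy-3-methoxybenzoic acid)
Product: 22 4-{[tert-butyl(dimethyl)silyl]oxy}-3-methoxybenzoic acid, via bis-silyl derivative 21 (not isolated)
Conditions: t-BuMe2SiCl (2.3 equiv), imidazole, DMF, rt; then AcOH/THF/H2O (3:1:1), rt
Reagents that add atoms: tert-butyldimethylsilyl chloride CC(C)(C)[Si](C)(C)Cl
Why: Silylation of both acidic groups followed by selective hydrolysis, silyl esters being far more labile to mild aqueous acid than aryl silyl ethers.

Step 14
Reactants: 19 (1R,3Z,7Z,9R,10R)-3,7-dimethyl-10-(propan-2-yl)-9-{[tri(propan-2-yl)silyl]oxy}cyclodeca-3,7-dien-1-ol; 22 4-{[tert-butyl(dimethyl)silyl]oxy}-3-methoxybenzoic acid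
Product: 23 (1R,3Z,7Z,9R,10R)-3,7-dimethyl-10-(propan-2-yl)-9-{[tri(propan-2-yl)silyl]oxy}cyclodeca-3,7-dien-1-yl 4-{[tert-butyl(dimethyl)silyl]oxy}-3-methoxybenzoate
Conditions: DCC, DMAP (1 equiv), CH2Cl2, 0 °C → rt
Reagents that add atoms: none
Why: Steglich esterification; the acylpyridinium intermediate should acylate the single free, hindered secondary hydroxyl at O8 with retention of configuration, O6 being silylated.

Step 15
Reactants: 23 (1R,3Z,7Z,9R,10R)-3,7-dimethyl-10-(propan-2-yl)-9-{[tri(propan-2-yl)silyl]oxy}cyclodeca-3,7-dien-1-yl 4-{[tert-butyl(dimethyl)silyl]oxy}-3-methoxybenzoate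
Product: 24 (1R,3Z,7Z,9R,10S)-9-hydroxy-3,7-dimethyl-10-(propan-2-yl)cyclodeca-3,7-dien-1-yl 4-hydroxy-3-methoxybenzoate
Conditions: Bu4NF, AcOH (1:1), THF, 0 °C → rt
Reagents that add atoms: none
Why: Fluoride-mediated cleavage of both silyl ethers in one operation; the acetic acid buffer keeps phenoxide and alkoxide concentrations low so that the acyl group should stay on O8.

## Compound list

1 | 4-methylanisole | COc1ccc(C)cc1 | starting material
2 | 1-methoxy-4-methylcyclohexa-1,4-diene | COC1=CCC(C)=CC1 | intermediate
3 | methyl (3Z)-6-hydroperoxy-6-methoxy-4-methylhex-3-enoate | COC(OO)C/C(C)=C\CC(=O)OC | intermediate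
4 | methyl (3Z)-4-methyl-6-oxohex-3-enoate | O=CC/C(C)=C\CC(=O)OC | intermediate
5 | 3-methylbutanoyl chloride | CC(C)CC(=O)Cl | starting material
6 | propyne | CC#C | starting material
7 | 6-methylhept-2-yn-4-one | CC#CC(=O)CC(C)C | intermediate
8 | (2E)-2-methoxy-6-methylhept-2-en-4-one | CO/C(C)=C/C(=O)CC(C)C | intermediate
9 | lithium (2E,4Z)-2-methoxy-6-methylhepta-2,4-dien-4-olate | CO/C(C)=C/C(O[Li])=C/C(C)C | intermediate
10 | (2E,4Z)-2-methoxy-6-methyl-4-(trimethylsilyloxy)hepta-2,4-diene | CO/C(C)=C/C(O[Si](C)(C)C)=C/C(C)C | intermediate
11 | methyl (3Z,6R,9E)-10-methoxy-4-methyl-8-oxo-7-(propan-2-yl)-6-(trimethylsilyloxy)undeca-3,9-dienoate (both C7 epimers) | CO/C(C)=C/C(=O)C(C(C)C)[C@@H](C/C(C)=C\CC(=O)OC)O[Si](C)(C)C | intermediate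
12 | methyl (3Z)-4-methyl-5-[(2R)-6-methyl-4-oxo-3-(propan-2-yl)-3,4-dihydro-2H-pyran-2-yl]pent-3-enoate (both C3 epimers) | CC1=CC(=O)C(C(C)C)[C@@H](C/C(C)=C\CC(=O)OC)O1 | intermediate
13 | methyl (3Z)-4-methyl-5-[(2R,3R)-6-methyl-4-oxo-3-(propan-2-yl)-3,4-dihydro-2H-pyran-2-yl]pent-3-enoate | CC1=CC(=O)[C@H](C(C)C)[C@@H](C/C(C)=C\CC(=O)OC)O1 | intermediate
14 | methyl (3Z)-5-[(2R,3S,4S)-4-hydroxy-6-methyl-3-(propan-2-yl)-3,4-dihydro-2H-pyran-2-yl]-4-methylpent-3-enoate | CC1=C[C@@H](O)[C@H](C(C)C)[C@@H](C/C(C)=C\CC(=O)OC)O1 | intermediate
15 | methyl (3Z)-4-methyl-5-[(2R,3R,4S)-6-methyl-3-(propan-2-yl)-4-{[tri(propan-2-yl)silyl]oxy}-3,4-dihydro-2H-pyran-2-yl]pent-3-enoate | CC1=C[C@@H](O[Si](C(C)C)(C(C)C)C(C)C)[C@H](C(C)C)[C@@H](C/C(C)=C\CC(=O)OC)O1 | intermediate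
16 | (3Z)-4-methyl-5-[(2R,3R,4S)-6-methyl-3-(propan-2-yl)-4-{[tri(propan-2-yl)silyl]oxy}-3,4-dihydro-2H-pyran-2-yl]pent-3-en-1-ol | CC1=C[C@@H](O[Si](C(C)C)(C(C)C)C(C)C)[C@H](C(C)C)[C@@H](C/C(C)=C\CCO)O1 | intermediate
17 | (2R,3R,4S)-2-[(2Z)-5-bromo-2-methylpent-2-en-1-yl]-6-methyl-3-(propan-2-yl)-4-{[tri(propan-2-yl)silyl]oxy}-3,4-dihydro-2H-pyran | CC1=C[C@@H](O[Si](C(C)C)(C(C)C)C(C)C)[C@H](C(C)C)[C@@H](C/C(C)=C\CCBr)O1 | intermediate
18 | bromo{(3Z)-4-methyl-5-[(2R,3R,4S)-6-methyl-3-(propan-2-yl)-4-{[tri(propan-2-yl)silyl]oxy}-3,4-dihydro-2H-pyran-2-yl]pent-3-en-1-yl}magnesium | CC1=C[C@@H](O[Si](C(C)C)(C(C)C)C(C)C)[C@H](C(C)C)[C@@H](C/C(C)=C\CC[Mg]Br)O1 | intermediate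
19 | (1R,3Z,7Z,9R,10R)-3,7-dimethyl-10-(propan-2-yl)-9-{[tri(propan-2-yl)silyl]oxy}cyclodeca-3,7-dien-1-ol | O[C@@H]1C/C(C)=C\CC/C(C)=C\[C@@H](O[Si](C(C)C)(C(C)C)C(C)C)[C@@H]1C(C)C | intermediate
20 | vanillic acid (4-hydroxy-3-methoxybenzoic acid) | COc1cc(C(=O)O)ccc1O | starting material
21 | tert-butyl(dimethyl)silyl 4-{[tert-butyl(dimethyl)silyl]oxy}-3-methoxybenzoate | COc1cc(C(=O)O[Si](C)(C)C(C)(C)C)ccc1O[Si](C)(C)C(C)(C)C | intermediate
22 | 4-{[tert-butyl(dimethyl)silyl]oxy}-3-methoxybenzoic acid | COc1cc(C(=O)O)ccc1O[Si](C)(C)C(C)(C)C | intermediate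
23 | (1R,3Z,7Z,9R,10R)-3,7-dimethyl-10-(propan-2-yl)-9-{[tri(propan-2-yl)silyl]oxy}cyclodeca-3,7-dien-1-yl 4-{[tert-butyl(dimethyl)silyl]oxy}-3-methoxybenzoate | COc1cc(C(=O)O[C@@H]2C/C(C)=C\CC/C(C)=C\[C@@H](O[Si](C(C)C)(C(C)C)C(C)C)[C@@H]2C(C)C)ccc1O[Si](C)(C)C(C)(C)C | intermediate
24 | (1R,3Z,7Z,9R,10S)-9-hydroxy-3,7-dimethyl-10-(propan-2-yl)cyclodeca-3,7-dien-1-yl 4-hydroxy-3-methoxybenzoate | COc1cc(C(=O)O[C@@H]2C/C(C)=C\CC/C(C)=C\[C@@H](O)[C@@H]2C(C)C)ccc1O | target

## Step count and least certain steps

Total: 15 steps. Longest linear sequence: 12 steps (steps 3 to 12, then 14 and 15).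

Step 12 (key step). The most likely failures are:
- β-hydride elimination from the alkylnickel intermediate at the allylic C2 position, which would reduce the C4–O bond without closing the ring;
- intermolecular coupling leading to oligomers, because the eleven-membered metallacycle is slow to form;
- sluggish insertion of nickel into a trisubstituted enol ether;
- ionisation of the allylic C6–O bond by nickel;
- loss of Z geometry at C1=C10 through reversible cyclopropylcarbinyl rearrangement while the homoallylic Grignard reagent is formed.

Fallback with known chemistry, from 17 back to 19: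
- One equivalent of ozone at −78 °C followed by Me2S cleaves only the enol ether double bond, as in step 2, and gives the open-chain C5 aldehyde whose O8 is left as an acetate, F1.
- Wittig olefination with the ylide from (1-iodoethyl)triphenylphosphonium iodide and NaN(SiMe3)2 gives the Z-iodoalkene F2, with iodine on C4 cis to C6.
- NaI in acetone exchanges the primary bromide for iodide, giving the diiodide F3.
- Zinc dust activated with 1,2-dibromoethane and Me3SiCl inserts into the primary C–I bond only, giving the alkylzinc iodide F4.
- Slow addition of F4 to Pd(PPh3)4 in THF at 60 °C closes the ring by intramolecular Negishi coupling with retention at C4, giving the macrocyclic acetate F5.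
- K2CO3 in methanol removes the acetate and returns the sequence to 19.

Step 6. The likely failures are poor facial selectivity, because the reacting diene terminus carries an isopropyl group and the other terminus is fully substituted, and Lewis-acid-induced migration of the β,γ double bond of 4 into conjugation before the addition takes place.

Fallback by resolution, from 4 and 10 back to 14:
- BF3·OEt2 in place of the chiral catalyst gives 12 together with its C2 enantiomer, the (2S)-pyranone F6.
- Step 7 then gives 13 together with its enantiomer F7, and step 8 gives 14 together with its enantiomer F8.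
- Acylation with a Pseudomonas lipase and vinyl acetate should, by the usual empirical rule for secondary alcohols, esterify 14 to its acetate F9 and leave F8 untouched. If the enzyme prefers the other enantiomer, the unreacted alcohol is taken instead.
- Brief treatment of F9 with K2CO3 in methanol at 0 °C returns 14.

Step 7. The likely failures are an incomplete or slow equilibration, enolisation of the skipped ester by the same base with double-bond migration or loss of Z geometry, and erosion of C8 by reversible β-elimination of the ring oxygen.

Fallback, from 4 and 10 directly to 13: the equilibration is abandoned, and the cyclocondensation is run with a chiral zirconium–BINOLate catalyst of the type Zr(OtBu)4/3,3′-diiodo-BINOL. Such catalysts follow the anti-selective Mukaiyama aldol path and are known to give 2,3-trans-dihydropyranones directly, so C7 is set under kinetic catalyst control. No new compound arises.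

Step 15. The likely failures are migration of the acyl group from O8 to the neighbouring O6 once fluoride has generated an alkoxide or phenoxide, and slow cleavage of the hindered silyl ether at C6 under buffered conditions.

Fallback with an orthogonal phenol protecting group, from 19 and 20 to 24:
- 20 is acetylated with Ac2O and pyridine to 4-acetoxy-3-methoxybenzoic acid F10.
- DCC and DMAP couple F10 with 19 to give the silyl ether ester F11.
- HF·pyridine in THF/pyridine removes the silyl group without forming an alkoxide and gives the acetoxybenzoate F12.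
- Hydrazine acetate in DMF cleaves the phenolic acetate chemoselectively and gives 24.

## Further compounds

F1 | step 12 | open-chain C5 aldehyde from ozonolysis of 17, with O8 as acetate and C3 as bromide | O=C[C@@H](O[Si](C(C)C)(C(C)C)C(C)C)[C@H](C(C)C)[C@@H](C/C(C)=C\CCBr)OC(C)=O
F2 | step 12 | Z-iodoalkene (iodine on C4 cis to C6) with O8 acetate and C3 bromide | C/C(I)=C/[C@@H](O[Si](C(C)C)(C(C)C)C(C)C)[C@H](C(C)C)[C@@H](C/C(C)=C\CCBr)OC(C)=O
F3 | step 12 | Z-iodoalkene with O8 acetate and primary C3 iodide | C/C(I)=C/[C@@H](O[Si](C(C)C)(C(C)C)C(C)C)[C@H](C(C)C)[C@@H](C/C(C)=C\CCI)OC(C)=O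
F4 | step 12 | alkylzinc iodide at C3 derived from F3 | C/C(I)=C/[C@@H](O[Si](C(C)C)(C(C)C)C(C)C)[C@H](C(C)C)[C@@H](C/C(C)=C\CC[Zn]I)OC(C)=O
F5 | step 12 | (1R,3Z,7Z,9R,10R)-3,7-dimethyl-10-(propan-2-yl)-9-{[tri(propan-2-yl)silyl]oxy}cyclodeca-3,7-dien-1-yl acetate | CC(=O)O[C@@H]1C/C(C)=C\CC/C(C)=C\[C@@H](O[Si](C(C)C)(C(C)C)C(C)C)[C@@H]1C(C)C
F6 | step 6 | methyl (3Z)-4-methyl-5-[(2S)-6-methyl-4-oxo-3-(propan-2-yl)-3,4-dihydro-2H-pyran-2-yl]pent-3-enoate (both C3 epimers; C2 enantiomer of 12) | CC1=CC(=O)C(C(C)C)[C@H](C/C(C)=C\CC(=O)OC)O1
F7 | step 6 | methyl (3Z)-4-methyl-5-[(2S,3S)-6-methyl-4-oxo-3-(propan-2-yl)-3,4-dihydro-2H-pyran-2-yl]pent-3-enoate (enantiomer of 13) | CC1=CC(=O)[C@@H](C(C)C)[C@H](C/C(C)=C\CC(=O)OC)O1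
F8 | step 6 | methyl (3Z)-5-[(2S,3R,4R)-4-hydroxy-6-methyl-3-(propan-2-yl)-3,4-dihydro-2H-pyran-2-yl]-4-methylpent-3-enoate (enantiomer of 14) | CC1=C[C@H](O)[C@@H](C(C)C)[C@H](C/C(C)=C\CC(=O)OC)O1
F9 | step 6 | methyl (3Z)-5-[(2R,3R,4S)-4-acetoxy-6-methyl-3-(propan-2-yl)-3,4-dihydro-2H-pyran-2-yl]-4-methylpent-3-enoate (acetate of 14) | CC1=C[C@@H](OC(C)=O)[C@H](C(C)C)[C@@H](C/C(C)=C\CC(=O)OC)O1
F0 | step 7 | none | none
F10 | step 15 | 4-acetoxy-3-methoxybenzoic acid | COc1cc(C(=O)O)ccc1OC(C)=O
F11 | step 15 | (1R,3Z,7Z,9R,10R)-3,7-dimethyl-10-(propan-2-yl)-9-{[tri(propan-2-yl)silyl]oxy}cyclodeca-3,7-dien-1-yl 4-acetoxy-3-methoxybenzoate | COc1cc(C(=O)O[C@@H]2C/C(C)=C\CC/C(C)=C\[C@@H](O[Si](C(C)C)(C(C)C)C(C)C)[C@@H]2C(C)C)ccc1OC(C)=O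
F12 | step 15 | (1R,3Z,7Z,9R,10S)-9-hydroxy-3,7-dimethyl-10-(propan-2-yl)cyclodeca-3,7-dien-1-yl 4-acetoxy-3-methoxybenzoate | COc1cc(C(=O)O[C@@H]2C/C(C)=C\CC/C(C)=C\[C@@H](O)[C@@H]2C(C)C)ccc1OC(C)=O
A1 | alternative 1 | (4Z,8Z)-5,9-dimethyl-2-(propan-2-yl)cyclodeca-4,8-diene-1,3-dione | O=C1C/C(C)=C\CC/C(C)=C\C(=O)C1C(C)C
A2 | alternative 1 | racemic cis-fused 2,6-dimethyl-9-(propan-2-yl)-8-(trimethylsilyloxy)bicyclo[6.2.0]deca-2,6-dien-10-one | CC(C)C1C(=O)C2/C(C)=C\CC/C(C)=C\C12O[Si](C)(C)C
A3 | alternative 1 | (1Z,5Z)-1,5-dimethylcycloocta-1,5-diene | C/C1=C/CC/C(C)=C\CC1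
A4 | alternative 2 | (1R,2Z,6Z,9R,10S)-9-[(4-methoxyphenyl)methoxy]-3,7-dimethyl-10-(prop-1-en-2-yl)cyclodeca-2,6-dien-1-ol | COc1ccc(CO[C@@H]2C/C(C)=C\CC/C(C)=C\[C@@H](O)[C@@H]2C(C)=C)cc1
A5 | alternative 2 | (2Z,6Z,9R,10E)-12-bromo-9-[(4-methoxyphenyl)methoxy]-3,7,11-trimethyldodeca-2,6,10-trienal | O=C/C=C(C)\CC/C=C(C)\C[C@@H](OCc1ccc(OC)cc1)/C=C(\C)CBr
A6 | alternative 3 | (2Z,6Z,9R,10R)-9-{[tert-butyl(dimethyl)silyl]oxy}-3,7-dimethyl-10-(propan-2-yl)cyclodeca-2,6-dien-1-one | CC(C)(C)[Si](C)(C)O[C@@H]1C/C(C)=C\CC/C(C)=C\C(=O)[C@@H]1C(C)C
A7 | alternative 3 | cis-fused 9-{[tert-butyl(dimethyl)silyl]oxy}-1-hydroxy-3,7-dimethyl-10-(propan-2-yl)bicyclo[5.3.0]dec-2-en-6-yl methanesulfonate | CC1=C[C@]2(O)[C@H](C(C)C)[C@H](O[Si](C)(C)C(C)(C)C)C[C@]2(C)[C@H](OS(C)(=O)=O)CC1
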